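The route rests on a Diels–Alder disconnection of the cyclohexene ring (C3a, C4, C5, C6, C7, C7a): its C6=C7 alkene, flanked by the contiguous quaternary pair C4/C5 and by the ring-fusion carbons, marks it as the adduct of a C7a=C7–C6=C5 diene and a C4=C3a enal. One thermal intramolecular cycloaddition of an acyclic (2E,7E,9E,11E)-tetraenal forms C4–C5 and C3a–C7a, closes the six-membered ring last (the cyclopentane with it) and sets four stereocentres. Two tether stereocentres, each allylic to an ethyl-bearing alkene, steer face and ring fusion. The precursor arises from a vinylogous aldol reaction and three olefinations; desilylation and Jones oxidation finish.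

Key step: step 13

Numbering: ring positions follow 1H-indene; acyclic intermediates are numbered from the acyl/dienophile carbonyl carbon (C1) to the phenyl-bearing carbon (C12).

Remark: step 5 assumes the usual sense of induction for valinol-derived vinylketene silyl N,O-acetals (aldehyde enters anti to the isopropyl group, so the (R)-auxiliary gives the 4R adduct); were the sense opposite, the (S)-oxazolidinone would be used and nothing else changes.

Step 1
Reactants: 1 methyl (R)-3-hydroxy-2-methylpropanoate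
Product: 2 methyl (R)-3-[(tert-butyldimethylsilyl)oxy]-2-methylpropanoate
Conditions: TBSCl, imidazole, CH2Cl2, 0 °C to rt
Reagents that add atoms: tert-butyldimethylsilyl chloride, CC(C)(C)[Si](C)(C)Cl
Why: Standard silylation of a primary alcohol, which does not involve the stereocentre.

Step 2
Reactants: 2 methyl (R)-3-[(tert-butyldimethylsilyl)oxy]-2-methylpropanoate
Product: 3 (R)-3-[(tert-butyldimethylsilyl)oxy]-2-methylpropanal
Conditions: iBu2AlH (1.1 equiv), CH2Cl2, −78 °C; MeOH, then aq. sodium potassium tartrate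
Reagents that add atoms: none
Why: Partial reduction of an ester with diisobutylaluminium hydride at low temperature should stop at the aldehyde, which is used crude so that the α-stereocentre is not epimerised.

Step 3
Reactants: 4 (E)-2-ethylhex-2-enoic acid; 5 (R)-4-isopropyloxazolidin-2-one
Product: 7 (R)-3-[(E)-2-ethylhex-2-enoyl]-4-isopropyloxazolidin-2-one, via mixed pivalic anhydride 6 (not isolated)
Conditions: PivCl, Et3N, THF, −20 °C; then 5, LiCl, rt
Reagents that add atoms: none
Why: N-acylation of an oxazolidinone through a mixed anhydride (LiCl/Et3N protocol) is standard for α,β-unsaturated acids and leaves the E alkene untouched.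

Step 4
Reactants: 7 (R)-3-[(E)-2-ethylhex-2-enoyl]-4-isopropyloxazolidin-2-one
Product: 9 (R)-3-[(1E,3E)-1-[(tert-butyldimethylsilyl)oxy]-2-ethylhexa-1,3-dien-1-yl]-4-isopropyloxazolidin-2-one, via sodium dienolate 8 (not isolated)
Conditions: NaN(SiMe3)2, THF, −78 °C; then TBSCl, −78 °C
Reagents that add atoms: tert-butyldimethylsilyl chloride, CC(C)(C)[Si](C)(C)Cl
Why: γ-Deprotonation of a 2-alkyl-2-enoyl oxazolidinone gives the extended dienolate, and O-silylation should furnish the (1E,3E)-vinylketene silyl N,O-acetal as is general for this substrate class.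

Step 5
Reactants: 3 (R)-3-[(tert-butyldimethylsilyl)oxy]-2-methylpropanal; 9 (R)-3-[(1E,3E)-1-[(tert-butyldimethylsilyl)oxy]-2-ethylhexa-1,3-dien-1-yl]-4-isopropyloxazolidin-2-one
Product: 10 (R)-3-[(2E,4R,5R,6R)-7-[(tert-butyldimethylsilyl)oxy]-2,4-diethyl-5-hydroxy-6-methylhept-2-enoyl]-4-isopropyloxazolidin-2-one
Conditions: TiCl4 (1.0 equiv), CH2Cl2, −78 to −40 °C; aq. NaHCO3
Reagents that add atoms: none
Why: In this vinylogous Mukaiyama aldol reaction the TiCl4-bound aldehyde should attack the γ-carbon through an open transition state on the face opposite the isopropyl group of the perpendicular oxazolidinone (sets C4 and the 4,5-anti relation, E-enoyl unit retained), while Felkin–Anh addition to the non-chelating α-methyl aldehyde gives the 5,6-syn relation, so reagent and substrate control are matched.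

Step 6
Reactants: 10 (R)-3-[(2E,4R,5R,6R)-7-[(tert-butyldimethylsilyl)oxy]-2,4-diethyl-5-hydroxy-6-methylhept-2-enoyl]-4-isopropyloxazolidin-2-one
Product: 11 (R)-3-[(2E,4R,5R,6R)-5,7-bis[(tert-butyldimethylsilyl)oxy]-2,4-diethyl-6-methylhept-2-enoyl]-4-isopropyloxazolidin-2-one
Conditions: TBSOTf, 2,6-lutidine, CH2Cl2, −78 to 0 °C
Reagents that add atoms: tert-butyldimethylsilyl trifluoromethanesulfonate, CC(C)(C)[Si](C)(C)OS(=O)(=O)C(F)(F)F
Why: Silyl triflate silylation of the hindered secondary alcohol protects C5 against retro-aldol cleavage and oxidation in the following steps.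

Step 7
Reactants: 11 (R)-3-[(2E,4R,5R,6R)-5,7-bis[(tert-butyldimethylsilyl)oxy]-2,4-diethyl-6-methylhept-2-enoyl]-4-isopropyloxazolidin-2-one
Product: 12 (R)-3-[(2E,4R,5R,6R)-5-[(tert-butyldimethylsilyl)oxy]-2,4-diethyl-7-hydroxy-6-methylhept-2-enoyl]-4-isopropyloxazolidin-2-one
Conditions: HF·pyridine, pyridine, THF, 0 °C to rt
Reagents that add atoms: none
Why: Under buffered HF·pyridine a primary silyl ether is cleaved much faster than a secondary one flanked by two branched carbons.

Step 8
Reactants: 12 (R)-3-[(2E,4R,5R,6R)-5-[(tert-butyldimethylsilyl)oxy]-2,4-diethyl-7-hydroxy-6-methylhept-2-enoyl]-4-isopropyloxazolidin-2-one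
Product: 13 (R)-3-[(2E,4R,5R,6S)-5-[(tert-butyldimethylsilyl)oxy]-2,4-diethyl-6-methyl-7-oxohept-2-enoyl]-4-isopropyloxazolidin-2-one
Conditions: Dess–Martin periodinane, NaHCO3, CH2Cl2, 0 °C to rt
Reagents that add atoms: none
Why: Buffered Dess–Martin oxidation should give the α-branched aldehyde without epimerisation (the change of the C6 descriptor is a priority change only), and it is used at once.

Step 9
Reactants: 13 (R)-3-[(2E,4R,5R,6S)-5-[(tert-butyldimethylsilyl)oxy]-2,4-diethyl-6-methyl-7-oxohept-2-enoyl]-4-isopropyloxazolidin-2-one; 14 2-(triphenylphosphoranylidene)butanal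
Product: 15 (R)-3-[(2E,4R,5S,6R,7E)-5-[(tert-butyldimethylsilyl)oxy]-2,4,8-triethyl-6-methyl-9-oxonona-2,7-dienoyl]-4-isopropyloxazolidin-2-one
Conditions: toluene, 80 °C
Reagents that add atoms: none
Why: Wittig reaction with the formyl-stabilised ylide should give the E-trisubstituted enal, and the saturated aldehyde reacts much faster than the enal that is formed.

Step 10
Reactants: 15 (R)-3-[(2E,4R,5S,6R,7E)-5-[(tert-butyldimethylsilyl)oxy]-2,4,8-triethyl-6-methyl-9-oxonona-2,7-dienoyl]-4-isopropyloxazolidin-2-one; 14 2-(triphenylphosphoranylidene)butanal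
Product: 16 (R)-3-[(2E,4R,5S,6R,7E,9E)-5-[(tert-butyldimethylsilyl)oxy]-2,4,8,10-tetraethyl-6-methyl-11-oxoundeca-2,7,9-trienoyl]-4-isopropyloxazolidin-2-one
Conditions: toluene, 110 °C
Reagents that add atoms: none
Why: A second Wittig homologation on the enal should again give the E alkene, and the dienal product is a still poorer electrophile, which limits over-homologation.

Step 11
Reactants: 16 (R)-3-[(2E,4R,5S,6R,7E,9E)-5-[(tert-butyldimethylsilyl)oxy]-2,4,8,10-tetraethyl-6-methyl-11-oxoundeca-2,7,9-trienoyl]-4-isopropyloxazolidin-2-one; 17 diethyl benzylphosphonate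
Product: 19 (R)-3-[(2E,4R,5S,6R,7E,9E,11E)-5-[(tert-butyldimethylsilyl)oxy]-2,4,8,10-tetraethyl-6-methyl-12-phenyldodeca-2,7,9,11-tetraenoyl]-4-isopropyloxazolidin-2-one, via sodium phosphonate carbanion 18 (not isolated)
Conditions: 17, NaN(SiMe3)2, THF, −78 °C; then 16, −78 to 0 °C
Reagents that add atoms: none
Why: Horner–Wadsworth–Emmons olefination with a benzylic phosphonate anion should give the E-styryl alkene, the aldehyde being far more electrophilic than the twisted imide, which remains as a masked dienophile now that the electron-rich diene is complete.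

Step 12
Reactants: 19 (R)-3-[(2E,4R,5S,6R,7E,9E,11E)-5-[(tert-butyldimethylsilyl)oxy]-2,4,8,10-tetraethyl-6-methyl-12-phenyldodeca-2,7,9,11-tetraenoyl]-4-isopropyloxazolidin-2-one
Product: 20 (2E,4R,5S,6R,7E,9E,11E)-5-[(tert-butyldimethylsilyl)oxy]-2,4,8,10-tetraethyl-6-methyl-12-phenyldodeca-2,7,9,11-tetraenal
Conditions: iBu2AlH (1.5 equiv), CH2Cl2, −78 °C; aq. sodium potassium tartrate, product kept cold
Reagents that add atoms: none
Why: Low-temperature partial reduction of the N-acyloxazolidinone should release the enal (and the recoverable auxiliary) only on work-up, which unmasks the dienophile without touching a stereocentre.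

Step 13
Reactants: 20 (2E,4R,5S,6R,7E,9E,11E)-5-[(tert-butyldimethylsilyl)oxy]-2,4,8,10-tetraethyl-6-methyl-12-phenyldodeca-2,7,9,11-tetraenal
Product: 21 (1R,2S,3R,3aS,4S,5R,7aS)-2-[(tert-butyldimethylsilyl)oxy]-3,4,5,7-tetraethyl-1-methyl-5-[(E)-2-phenylethenyl]-2,3,3a,4,5,7a-hexahydro-1H-indene-4-carbaldehyde
Conditions: toluene (degassed, 0.01 M, BHT), 100 °C, sealed tube
Reagents that add atoms: none
Why: A concerted, suprafacial [4+2] cycloaddition (type 1 intramolecular Diels–Alder reaction of a 1,3,8-nonatriene carrying a terminally activated E-dienophile) should take place on heating; the closest known class is the cyclisation of nona-2,7,9-trienals to trans-hydrindenes. The six-membered ring closes by simultaneous formation of C4–C5 and C3a–C7a between the (7E,9E)-diene and the (2E)-enal, and the five-membered ring closes as the three-atom tether (chain carbons 4 to 6) becomes the fused bridge between these two new bonds. The E-enal fixes the C3a/C4 relation (formyl cis to H-3a), the diene geometry (tether and styryl both outside) fixes the C5/C7a relation, and the endo orientation of the formyl group links the two pairs (formyl cis to styryl) and gives the trans ring fusion. The absolute sense comes from the two tether stereocentres: each keeps its hydrogen in the plane of the neighbouring alkene to avoid A(1,3) strain with the vinylic ethyl group (on chain C8 of the diene and chain C2 of the enal), which places the tether on one face of each π-system. Because these two centres are 1,3-anti, both preferences can be met only in the endo, trans-fused transition state, so facial and endo/exo selectivity are both secured by the substrate. The step must also outrun [1,5]-hydrogen shift in the Z-ethyl-bearing diene, which intramolecularity and enal activation at about 100 °C should ensure.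

Step 14
Reactants: 21 (1R,2S,3R,3aS,4S,5R,7aS)-2-[(tert-butyldimethylsilyl)oxy]-3,4,5,7-tetraethyl-1-methyl-5-[(E)-2-phenylethenyl]-2,3,3a,4,5,7a-hexahydro-1H-indene-4-carbaldehyde
Product: 22 (1R,2S,3R,3aS,4S,5R,7aS)-3,4,5,7-tetraethyl-2-hydroxy-1-methyl-5-[(E)-2-phenylethenyl]-2,3,3a,4,5,7a-hexahydro-1H-indene-4-carbaldehyde
Conditions: aq. HF (48%), MeCN, rt to 40 °C
Reagents that add atoms: none
Why: Acidic fluoride cleavage of the secondary silyl ether should leave the non-enolisable aldehyde and both alkenes untouched.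

Step 15
Reactants: 22 (1R,2S,3R,3aS,4S,5R,7aS)-3,4,5,7-tetraethyl-2-hydroxy-1-methyl-5-[(E)-2-phenylethenyl]-2,3,3a,4,5,7a-hexahydro-1H-indene-4-carbaldehyde
Product: 24 (1R,3R,3aS,4S,5R,7aS)-3,4,5,7-tetraethyl-1-methyl-2-oxo-5-[(E)-2-phenylethenyl]-2,3,3a,4,5,7a-hexahydro-1H-indene-4-carboxylic acid, via keto aldehyde 23 (not isolated)
Conditions: CrO3, H2SO4, acetone/H2O, 0 °C (Jones oxidation)
Reagents that add atoms: water, O
Why: Jones oxidation should take the secondary alcohol to the ketone and the aldehyde, through its hydrate, to the carboxylic acid in one operation; C1 and C3 already carry their alkyl groups trans to the neighbouring ring bonds, the thermodynamically preferred arrangement, so acid should not erode them.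

Compound list
1 | methyl (R)-3-hydroxy-2-methylpropanoate | COC(=O)[C@H](C)CO | starting material
2 | methyl (R)-3-[(tert-butyldimethylsilyl)oxy]-2-methylpropanoate | COC(=O)[C@H](C)CO[Si](C)(C)C(C)(C)C | intermediate
3 | (R)-3-[(tert-butyldimethylsilyl)oxy]-2-methylpropanal | O=C[C@H](C)CO[Si](C)(C)C(C)(C)C | intermediate
4 | (E)-2-ethylhex-2-enoic acid | CCC/C=C(\CC)C(=O)O | starting material
5 | (R)-4-isopropyloxazolidin-2-one | CC(C)[C@@H]1COC(=O)N1 | starting material
6 | mixed pivalic anhydride: (E)-2-ethylhex-2-enoic pivalic anhydride | CCC/C=C(\CC)C(=O)OC(=O)C(C)(C)C | intermediate (not isolated)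
7 | (R)-3-[(E)-2-ethylhex-2-enoyl]-4-isopropyloxazolidin-2-one | CCC/C=C(\CC)C(=O)N1[C@H](C(C)C)COC1=O | intermediate
8 | sodium dienolate of 7 | CC/C=C/C(CC)=C(/[O-])N1[C@H](C(C)C)COC1=O.[Na+] | intermediate (not isolated)
9 | (R)-3-[(1E,3E)-1-[(tert-butyldimethylsilyl)oxy]-2-ethylhexa-1,3-dien-1-yl]-4-isopropyloxazolidin-2-one | CC/C=C/C(CC)=C(/O[Si](C)(C)C(C)(C)C)N1[C@H](C(C)C)COC1=O | intermediate
10 | (R)-3-[(2E,4R,5R,6R)-7-[(tert-butyldimethylsilyl)oxy]-2,4-diethyl-5-hydroxy-6-methylhept-2-enoyl]-4-isopropyloxazolidin-2-one | O=C(/C(CC)=C/[C@@H](CC)[C@@H](O)[C@H](C)CO[Si](C)(C)C(C)(C)C)N1[C@H](C(C)C)COC1=O | intermediate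
11 | (R)-3-[(2E,4R,5R,6R)-5,7-bis[(tert-butyldimethylsilyl)oxy]-2,4-diethyl-6-methylhept-2-enoyl]-4-isopropyloxazolidin-2-one | O=C(/C(CC)=C/[C@@H](CC)[C@@H](O[Si](C)(C)C(C)(C)C)[C@H](C)CO[Si](C)(C)C(C)(C)C)N1[C@H](C(C)C)COC1=O | intermediate
12 | (R)-3-[(2E,4R,5R,6R)-5-[(tert-butyldimethylsilyl)oxy]-2,4-diethyl-7-hydroxy-6-methylhept-2-enoyl]-4-isopropyloxazolidin-2-one | O=C(/C(CC)=C/[C@@H](CC)[C@@H](O[Si](C)(C)C(C)(C)C)[C@H](C)CO)N1[C@H](C(C)C)COC1=O | intermediate
13 | (R)-3-[(2E,4R,5R,6S)-5-[(tert-butyldimethylsilyl)oxy]-2,4-diethyl-6-methyl-7-oxohept-2-enoyl]-4-isopropyloxazolidin-2-one | O=C(/C(CC)=C/[C@@H](CC)[C@@H](O[Si](C)(C)C(C)(C)C)[C@H](C)C=O)N1[C@H](C(C)C)COC1=O | intermediate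
14 | 2-(triphenylphosphoranylidene)butanal | CCC(C=O)=P(c1ccccc1)(c1ccccc1)c1ccccc1 | starting material
15 | (R)-3-[(2E,4R,5S,6R,7E)-5-[(tert-butyldimethylsilyl)oxy]-2,4,8-triethyl-6-methyl-9-oxonona-2,7-dienoyl]-4-isopropyloxazolidin-2-one | O=C(/C(CC)=C/[C@@H](CC)[C@@H](O[Si](C)(C)C(C)(C)C)[C@H](C)/C=C(\CC)C=O)N1[C@H](C(C)C)COC1=O | intermediate
16 | (R)-3-[(2E,4R,5S,6R,7E,9E)-5-[(tert-butyldimethylsilyl)oxy]-2,4,8,10-tetraethyl-6-methyl-11-oxoundeca-2,7,9-trienoyl]-4-isopropyloxazolidin-2-one | O=C(/C(CC)=C/[C@@H](CC)[C@@H](O[Si](C)(C)C(C)(C)C)[C@H](C)/C=C(\CC)/C=C(\CC)C=O)N1[C@H](C(C)C)COC1=O | intermediate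
17 | diethyl benzylphosphonate | CCOP(=O)(Cc1ccccc1)OCC | starting material
18 | sodium phosphonate carbanion of 17 | CCOP(=O)([CH-]c1ccccc1)OCC.[Na+] | intermediate (not isolated)
19 | (R)-3-[(2E,4R,5S,6R,7E,9E,11E)-5-[(tert-butyldimethylsilyl)oxy]-2,4,8,10-tetraethyl-6-methyl-12-phenyldodeca-2,7,9,11-tetraenoyl]-4-isopropyloxazolidin-2-one | O=C(/C(CC)=C/[C@@H](CC)[C@@H](O[Si](C)(C)C(C)(C)C)[C@H](C)/C=C(\CC)/C=C(\CC)/C=C/c1ccccc1)N1[C@H](C(C)C)COC1=O | intermediate
20 | (2E,4R,5S,6R,7E,9E,11E)-5-[(tert-butyldimethylsilyl)oxy]-2,4,8,10-tetraethyl-6-methyl-12-phenyldodeca-2,7,9,11-tetraenal | O=C/C(CC)=C/[C@@H](CC)[C@@H](O[Si](C)(C)C(C)(C)C)[C@H](C)/C=C(\CC)/C=C(\CC)/C=C/c1ccccc1 | intermediate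
21 | (1R,2S,3R,3aS,4S,5R,7aS)-2-[(tert-butyldimethylsilyl)oxy]-3,4,5,7-tetraethyl-1-methyl-5-[(E)-2-phenylethenyl]-2,3,3a,4,5,7a-hexahydro-1H-indene-4-carbaldehyde | CCC1=C[C@](/C=C/c2ccccc2)(CC)[C@@](CC)(C=O)[C@H]2[C@H]1[C@@H](C)[C@H](O[Si](C)(C)C(C)(C)C)[C@@H]2CC | intermediate
22 | (1R,2S,3R,3aS,4S,5R,7aS)-3,4,5,7-tetraethyl-2-hydroxy-1-methyl-5-[(E)-2-phenylethenyl]-2,3,3a,4,5,7a-hexahydro-1H-indene-4-carbaldehyde | CCC1=C[C@](/C=C/c2ccccc2)(CC)[C@@](CC)(C=O)[C@H]2[C@H]1[C@@H](C)[C@H](O)[C@@H]2CC | intermediate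
23 | keto aldehyde: (1R,3R,3aS,4S,5R,7aS)-3,4,5,7-tetraethyl-1-methyl-2-oxo-5-[(E)-2-phenylethenyl]-2,3,3a,4,5,7a-hexahydro-1H-indene-4-carbaldehyde | CCC1=C[C@](/C=C/c2ccccc2)(CC)[C@@](CC)(C=O)[C@H]2[C@H]1[C@@H](C)C(=O)[C@@H]2CC | intermediate (not isolated)
24 | (1R,3R,3aS,4S,5R,7aS)-3,4,5,7-tetraethyl-1-methyl-2-oxo-5-[(E)-2-phenylethenyl]-2,3,3a,4,5,7a-hexahydro-1H-indene-4-carboxylic acid | CCC1=C[C@](/C=C/c2ccccc2)(CC)[C@@](CC)(C(=O)O)[C@H]2[C@H]1[C@@H](C)C(=O)[C@@H]2CC | target

Total step count: 15. Longest linear sequence: 13 steps (steps 1, 2 and 5 to 15 from compound 1; the branch through steps 3 and 4 is equally long).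

Steps most likely to fail

Step 13. The cycloaddition may be too slow at temperatures where the Z-ethyl-substituted diene undergoes [1,5]-hydrogen migration, or closure through the exo transition state may erode the trans ring fusion. The fallback sets out from 20 and returns at 21, and replaces the neutral thermal cycloaddition by an ionic Diels–Alder reaction. Treatment of 20 with 1,2-bis(trimethylsilyloxy)ethane and catalytic TMSOTf (CH2Cl2, −78 °C) should give the ethylene acetal of tetraenal 20 F1. More TMSOTf (−78 to −40 °C) opens the dioxolane to an allyl oxocarbenium ion, a far stronger dienophile, which should cyclise at low temperature through the same A(1,3)-controlled geometry to the ethylene acetal of cycloadduct 21 F2. Acetal hydrolysis (pyridinium p-toluenesulfonate, acetone/water, 50 °C) then gives 21.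

Step 5. Conversion may be poor, or face selectivity eroded, when the hindered γ-ethyl nucleophile meets the α-branched aldehyde; an induction sense different from the model would make the pairing mismatched. The fallback sets out from 3 and returns at 11, and builds the C4–C5 bond by a substrate-controlled allylation followed by olefination.
- Nozaki–Hiyama allylation of 3 with (E)-1-bromopent-2-ene and CrCl2 (THF, 0 °C to rt) should give (2R,3R,4R)-1-[(tert-butyldimethylsilyl)oxy]-4-ethyl-2-methylhex-5-en-3-ol F3. The 4,5-anti relation comes from the chair transition state of the allylchromium reagent and the 5,6-syn relation from Felkin–Anh addition; minor isomers are removed by chromatography.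
- TBSOTf and 2,6-lutidine give (3R,4R,5R)-4,6-bis[(tert-butyldimethylsilyl)oxy]-3-ethyl-5-methylhex-1-ene F4.
- Ozonolysis (O3, CH2Cl2, −78 °C; PPh3) gives (2S,3S,4R)-3,5-bis[(tert-butyldimethylsilyl)oxy]-2-ethyl-4-methylpentanal F5.
- The olefination partner is made from 5: n-BuLi, then 2-bromobutanoyl bromide, gives (4R)-3-(2-bromobutanoyl)-4-isopropyloxazolidin-2-one F6, and an Arbuzov reaction with P(OEt)3 at 120 °C gives diethyl {1-[(R)-4-isopropyl-2-oxooxazolidin-3-yl]-1-oxobutan-2-yl}phosphonate F7.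
- Horner–Wadsworth–Emmons reaction of F5 with F7 (LiCl, iPr2NEt, MeCN, rt) should give the E-enoyl imide 11.

Step 12. Hydride delivery to the twisted, hindered imide may be slow, or reduction may run on to the allylic alcohol. The fallback sets out from 19 and returns at 20, and separates removal of the auxiliary from adjustment of the oxidation level. LiBH4 (MeOH, Et2O, 0 °C) should reduce 19 fully to (2E,4R,5S,6R,7E,9E,11E)-5-[(tert-butyldimethylsilyl)oxy]-2,4,8,10-tetraethyl-6-methyl-12-phenyldodeca-2,7,9,11-tetraen-1-ol F8. Chemoselective allylic oxidation with MnO2 (CH2Cl2, rt) then gives 20.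

Further compounds
F1 | step 13 | ethylene acetal of tetraenal 20 | C1(/C(CC)=C/[C@@H](CC)[C@@H](O[Si](C)(C)C(C)(C)C)[C@H](C)/C=C(\CC)/C=C(\CC)/C=C/c2ccccc2)OCCO1
F2 | step 13 | ethylene acetal of cycloadduct 21 | CCC1=C[C@](/C=C/c2ccccc2)(CC)[C@@](CC)(C3OCCO3)[C@H]2[C@H]1[C@@H](C)[C@H](O[Si](C)(C)C(C)(C)C)[C@@H]2CC
F3 | step 5 | (2R,3R,4R)-1-[(tert-butyldimethylsilyl)oxy]-4-ethyl-2-methylhex-5-en-3-ol | C=C[C@@H](CC)[C@@H](O)[C@H](C)CO[Si](C)(C)C(C)(C)C
F4 | step 5 | (3R,4R,5R)-4,6-bis[(tert-butyldimethylsilyl)oxy]-3-ethyl-5-methylhex-1-ene | C=C[C@@H](CC)[C@@H](O[Si](C)(C)C(C)(C)C)[C@H](C)CO[Si](C)(C)C(C)(C)C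
F5 | step 5 | (2S,3S,4R)-3,5-bis[(tert-butyldimethylsilyl)oxy]-2-ethyl-4-methylpentanal | O=C[C@@H](CC)[C@@H](O[Si](C)(C)C(C)(C)C)[C@H](C)CO[Si](C)(C)C(C)(C)C
F6 | step 5 | (4R)-3-(2-bromobutanoyl)-4-isopropyloxazolidin-2-one | CCC(Br)C(=O)N1[C@H](C(C)C)COC1=O
F7 | step 5 | diethyl {1-[(R)-4-isopropyl-2-oxooxazolidin-3-yl]-1-oxobutan-2-yl}phosphonate | CCC(C(=O)N1[C@H](C(C)C)COC1=O)P(=O)(OCC)OCC
F8 | step 12 | (2E,4R,5S,6R,7E,9E,11E)-5-[(tert-butyldimethylsilyl)oxy]-2,4,8,10-tetraethyl-6-methyl-12-phenyldodeca-2,7,9,11-tetraen-1-ol | OC/C(CC)=C/[C@@H](CC)[C@@H](O[Si](C)(C)C(C)(C)C)[C@H](C)/C=C(\CC)/C=C(\CC)/C=C/c1ccccc1
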